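With atoms numbered 1–34 along the target SMILES, ring F (C24, C25, C26, C31, C32) holds a quaternary C26 that carries a methyl and the C28 carboxyl between two CH2 groups, the pattern a Favorskii contraction leaves behind. The route therefore contracts a cis-fused 2-chloro-2-methylhydrindanone (chloride on the convex face, C33 masked as a dioxolane). In one operation this forges C25–C26, closes ring F and sets C26 by inversion, with the carboxyl convex. The diquinane is then turned into a C22 enal and joined to a C8-lithiated dihydropyran made from synthetic ent-caryophyllene. Nazarov closure of ring D and ester hydrolysis finish the target.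

Key step: step 5

Assumption: in steps 2 and 9 the catalyst antipode named is the one taken to give the drawn absolute configuration by the accepted facial-shielding models of activated oxazaborolidines; both antipodes come from commercial prolinols, so the other is used if the sense proves reversed.

Step 1
Reactants: 1 3-methylbut-3-en-2-one
Product: 2 3-methyl-2-(triisopropylsilyloxy)buta-1,3-diene
Conditions: i-Pr3SiOTf, Et3N, CH2Cl2, 0 °C → rt
Reagents that add atoms: triisopropylsilyl trifluoromethanesulfonate, CC(C)[Si](OS(=O)(=O)C(F)(F)F)(C(C)C)C(C)C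
Why: Silyl enol ether formation by soft enolisation; the ketone has α-hydrogens only on its methyl group, so only the 2-silyloxy diene can form.

Step 2
Reactants: 2 3-methyl-2-(triisopropylsilyloxy)buta-1,3-diene; 3 cyclopent-2-en-1-one
Product: 4 (3aS,7aR)-6-methyl-5-(triisopropylsilyloxy)-2,3,3a,4,7,7a-hexahydro-1H-inden-1-one
Conditions: protonated (R)-B-(o-tolyl)oxazaborolidine from α,α-diphenylprolinol, NTf2 counter-ion (20 mol%), CH2Cl2, −78 → −20 °C
Reagents that add atoms: none
Why: Catalytic enantioselective Diels–Alder reaction in which the cationic boron Lewis acid activates the enone and shields one face, the silyloxy group steers its CH2 terminus to the enone β-carbon (C24), and suprafacial addition sets C24 and C32 cis.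

Step 3
Reactants: 4 (3aS,7aR)-6-methyl-5-(triisopropylsilyloxy)-2,3,3a,4,7,7a-hexahydro-1H-inden-1-one
Product: 5 (3aS,6R,7aR)-6-chloro-6-methylhexahydro-1H-indene-1,5(4H)-dione
Conditions: NCS, NaHCO3, THF, −40 → 0 °C
Reagents that add atoms: N-chlorosuccinimide, O=C1CCC(=O)N1Cl
Why: Electrophilic α-chlorination of a silyl enol ether, which delivers chlorine regiospecifically to C26 and from the convex face of the cis-fused bicycle (anti to the five-membered ring), so the tertiary chloride is syn to the ring-fusion hydrogens.

Step 4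
Reactants: 5 (3aS,6R,7aR)-6-chloro-6-methylhexahydro-1H-indene-1,5(4H)-dione
Product: 6 (3a'S,6'R,7a'R)-6'-chloro-6'-methylhexahydrospiro[1,3-dioxolane-2,1'-inden]-5'(4'H)-one
Conditions: Me3SiOCH2CH2OSiMe3, Me3SiOTf (5 mol%), CH2Cl2, −78 → −20 °C
Reagents that add atoms: 1,2-bis(trimethylsilyloxy)ethane, C[Si](C)(C)OCCO[Si](C)(C)C
Why: Silyl-triflate-catalysed dioxolane formation under kinetic control, which takes the unhindered cyclopentanone C33 and leaves the C28 carbonyl (flanked by the quaternary C–Cl carbon and inductively deactivated) free, at a temperature where C32 does not epimerise.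

Step 5
Reactants: 6 (3a'S,6'R,7a'R)-6'-chloro-6'-methylhexahydrospiro[1,3-dioxolane-2,1'-inden]-5'(4'H)-one
Product: 8 methyl (2'S,3a'R,6a'S)-2'-methylhexahydro-1'H-spiro[1,3-dioxolane-2,4'-pentalene]-2'-carboxylate, via cyclopropanone 7 (not isolated)
Conditions: NaOMe (dry powder, 3 equiv), Et2O, 0 °C → rt
Reagents that add atoms: sodium methoxide, [Na+].[O-]C
Why: Favorskii rearrangement through a cyclopropanone: methoxide removes a C25 proton (C25 is the only α′-carbon with hydrogen, and the dioxolane blocks enolisation at C33), and the enolate carbon displaces the axial convex-face chloride from C26 by intramolecular backside attack to give 7. This 3-exo-tet closure forms C25–C26 and with it the five-membered ring F, so C26 is set by Walden inversion relative to the C–Cl bond installed in step 3. Methoxide then adds to C28 and the adduct opens by cleaving C25–C28, the bond that releases the less substituted carbanion, which leaves the ester on quaternary C26 with the carboxyl convex and the methyl concave. The closest known reaction is the contraction of 2-chloro-2-methylcyclohexanones to 1-methylcyclopentanecarboxylates, stereospecific with inversion in non-polar media. The step needs the concerted path to win over ionisation to an oxyallyl species and over E2 loss of HCl; heterogeneous NaOMe in ether, a chloride that can sit axial and anti to the enolate π-lobe in the cis-hydrindanone, and the single enolisable α′-position secure this.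

Step 6
Reactants: 8 methyl (2'S,3a'R,6a'S)-2'-methylhexahydro-1'H-spiro[1,3-dioxolane-2,4'-pentalene]-2'-carboxylate
Product: 9 methyl (2S,3aR,6aS)-2-methyl-4-oxooctahydropentalene-2-carboxylate
Conditions: 1 M HCl, THF, rt
Reagents that add atoms: water, O
Why: Acid-catalysed acetal hydrolysis, which is safe for C32 because the cis ring fusion of the bicyclo[3.3.0]octanone is the thermodynamic one, and which the hindered ester survives.

Step 7
Reactants: 9 methyl (2S,3aR,6aS)-2-methyl-4-oxooctahydropentalene-2-carboxylate
Product: 10 methyl (2S,3aR,6aR)-4-bromo-5-formyl-2-methyl-1,2,3,3a,6,6a-hexahydropentalene-2-carboxylate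
Conditions: PBr3, DMF, CHCl3, 0 → 60 °C; then aq NaOAc
Reagents that add atoms: N,N-dimethylformamide, CN(C)C=O; phosphorus tribromide, BrP(Br)Br; water, O
Why: Vilsmeier–Haack–Arnold bromoformylation, in which a conjugated β-bromo enal can arise only by enolisation towards the C22 methylene, so C20 is attached at C22 and bromide at C33 while the ester and C26 stay untouched.

Step 8
Reactants: 10 methyl (2S,3aR,6aR)-4-bromo-5-formyl-2-methyl-1,2,3,3a,6,6a-hexahydropentalene-2-carboxylate
Product: 11 methyl (2S,3aR,6aS)-5-formyl-2,4-dimethyl-1,2,3,3a,6,6a-hexahydropentalene-2-carboxylate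
Conditions: trimethylboroxine, Pd(PPh3)4 (zerovalent palladium, 5 mol%), K2CO3, 1,4-dioxane, 100 °C
Reagents that add atoms: trimethylboroxine, CB1OB(C)OB(C)O1
Why: Suzuki–Miyaura coupling of an activated β-bromo enal with a methylboron reagent installs C34 and tolerates both the aldehyde and the ester.

Step 9
Reactants: 12 cyclohex-2-en-1-one; 13 2-methylpropene
Product: 15 (1S,6S)-7,7-dimethylbicyclo[4.2.0]octan-2-one (cis-fused), via trans-fused photoadduct 14 (not isolated)
Conditions: hν (366 nm), (S)-prolinol-derived B-aryl oxazaborolidine·AlBr3 (50 mol%), CH2Cl2, −75 °C; then basic Al2O3, Et2O, rt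
Reagents that add atoms: none
Why: Lewis-acid-catalysed enantioselective [2+2] photocycloaddition, in which only the complexed enone absorbs at this wavelength, the alkene adds head-to-tail to its open face and fixes the non-epimerisable β-carbon (caryophyllene C1), and alumina then equilibrates the α-centre to the cis-fused ketone.

Step 10
Reactants: 15 (1S,6S)-7,7-dimethylbicyclo[4.2.0]octan-2-one
Product: 16 methyl (1S,6S)-7,7-dimethyl-2-oxobicyclo[4.2.0]octane-3-carboxylate (C3 epimers and enol)
Conditions: NaH, (MeO)2CO, THF, reflux; then AcOH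
Reagents that add atoms: dimethyl carbonate, COC(=O)OC
Why: Claisen-type methoxycarbonylation under thermodynamic control, which settles on the C3 methylene because only there is the β-keto ester enolisable.

Step 11
Reactants: 16 methyl (1S,6S)-7,7-dimethyl-2-oxobicyclo[4.2.0]octane-3-carboxylate
Product: 17 methyl (1S,3R,6S)-3,7,7-trimethyl-2-oxobicyclo[4.2.0]octane-3-carboxylate
Conditions: K2CO3, MeI, acetone, reflux
Reagents that add atoms: iodomethane, CI
Why: C-alkylation of the β-keto ester enolate builds the quaternary carbon that becomes caryophyllene C4, the methyl entering anti to the cyclobutane at a centre that step 16 erases.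

Step 12
Reactants: 17 methyl (1S,3R,6S)-3,7,7-trimethyl-2-oxobicyclo[4.2.0]octane-3-carboxylate
Product: 18 methyl (1S,2S,3R,6S)-3,7,7-trimethyl-5'-oxospiro[bicyclo[4.2.0]octane-2,2'-oxolane]-3-carboxylate
Conditions: SmI2 (2.5 equiv), methyl acrylate, t-BuOH, THF, −78 → 0 °C
Reagents that add atoms: methyl acrylate, C=CC(=O)OC
Why: Samarium-diiodide ketyl–olefin reductive coupling with in situ lactonisation, the ketyl adding to the acrylate on the face anti to the cyclobutane and supplying caryophyllene C6 and C7 (the carbinol centre is also erased in step 16).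

Step 13
Reactants: 18 methyl (1S,2S,3R,6S)-3,7,7-trimethyl-5'-oxospiro[bicyclo[4.2.0]octane-2,2'-oxolane]-3-carboxylate
Product: 20 1-hydroxy-4,4,8-trimethyltricyclo[6.3.0.0(2,5)]undecan-9-one (cyclobutane cis-fused; five-membered ring trans-fused with 1-OH syn and 8-CH3 anti to the cyclobutane), via bridged keto lactone 19 (not isolated)
Conditions: NaN(SiMe3)2, THF, −78 → 0 °C; then 2 M aq NaOH, 60 °C; then 2 M HCl, 50 °C
Reagents that add atoms: none
Why: Dieckmann condensation of the lactone enolate onto the neighbouring ester (5-exo-trig), followed by lactone hydrolysis and β-keto acid decarboxylation, gives the hydrindanone ketol that carries the 1,3-oxygen pattern needed for fragmentation.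

Step 14
Reactants: 20 1-hydroxy-4,4,8-trimethyltricyclo[6.3.0.0(2,5)]undecan-9-one
Product: 21 4,4,8-trimethyltricyclo[6.3.0.0(2,5)]undecane-1,9-diol (9-OH cis to 8-CH3 and trans to 1-OH)
Conditions: NaBH4, MeOH, 0 °C
Reagents that add atoms: none
Why: Borohydride reduction in which hydride attacks the cyclopentanone anti to the adjacent axial angular methyl (the situation of a 17-oxo steroid ring D), giving the carbinol cis to that methyl.

Step 15
Reactants: 21 4,4,8-trimethyltricyclo[6.3.0.0(2,5)]undecane-1,9-diol
Product: 22 1-hydroxy-4,4,8-trimethyltricyclo[6.3.0.0(2,5)]undecan-9-yl 4-methylbenzenesulfonate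
Conditions: TsCl, pyridine, DMAP (cat.), 0 °C → rt
Reagents that add atoms: 4-methylbenzenesulfonyl chloride, Cc1ccc(cc1)S(=O)(=O)Cl
Why: Selective sulfonylation of the secondary alcohol, the tertiary hydroxyl being inert under these conditions.

Step 16
Reactants: 22 1-hydroxy-4,4,8-trimethyltricyclo[6.3.0.0(2,5)]undecan-9-yl 4-methylbenzenesulfonate
Product: 24 (1S,4E,9R)-4,11,11-trimethylbicyclo[7.2.0]undec-4-en-8-one (trans-fused), via cis-fused cyclononenone 23 (not isolated)
Conditions: KOtBu, t-BuOH/THF, rt
Reagents that add atoms: none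
Why: Grob fragmentation of the 1,3-diol monotosylate, in which the tertiary alkoxide expels tosylate across the antiperiplanar ring-fusion bond, the cis methyl/tosylate relationship is transcribed stereospecifically into the E-trisubstituted alkene of the nine-membered ring, and the same base epimerises the α-carbon to the more stable trans-fused cyclobutane.

Step 17
Reactants: 24 (1S,4E,9R)-4,11,11-trimethylbicyclo[7.2.0]undec-4-en-8-one
Product: 25 (1S,4E,9R)-4,11,11-trimethyl-8-methylidenebicyclo[7.2.0]undec-4-ene (ent-β-caryophyllene)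
Conditions: Ph3PCH3Br, KOtBu, THF, 0 °C → rt
Reagents that add atoms: methyltriphenylphosphonium bromide, C[P+](c1ccccc1)(c1ccccc1)c1ccccc1.[Br-]
Why: Wittig methylenation with a non-stabilised ylide, harmless to C9 because the trans ring fusion is already the thermodynamic one.

Step 18
Reactants: 25 ent-β-caryophyllene; 26 prop-2-enal
Product: 27 3,4-dihydro-2H-pyran annulated across C4–C5 of the caryophyllane with oxygen on C4 (caryophyllene numbering 1S,4S,5R,9R; target atoms C1–C19 with C7–H and C8–H)
Conditions: acrolein (excess), hydroquinone (cat.), toluene, sealed tube, 150 °C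
Reagents that add atoms: none
Why: Thermal inverse-electron-demand oxa-Diels–Alder reaction, in which the strained E-alkene of the nine-membered ring reacts in preference to the exocyclic methylene, oxygen bonds to the more substituted C10, suprafacial addition keeps H5 and the C10 methyl trans, and attack on the exposed outer face of the dominant ring conformers (the face peracids also take) sets C5 and C10 relative to the cyclobutane.

Step 19
Reactants: 27 caryophyllane-fused dihydropyran; 11 methyl (2S,3aR,6aS)-5-formyl-2,4-dimethyl-1,2,3,3a,6,6a-hexahydropentalene-2-carboxylate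
Product: 29 C20 carbinol joining C8 of the dihydropyran to C22 of the hexahydropentalene ester (C20 epimers), via C8-lithio dihydropyran 28 (not isolated)
Conditions: t-BuLi, THF, −78 → 0 °C; then 11, −78 °C; aq NH4Cl
Reagents that add atoms: none
Why: α-Lithiation of the cyclic enol ether at C8 followed by 1,2-addition to the aldehyde, which is far more electrophilic than the hindered tertiary methyl ester, at a carbinol centre whose configuration is lost in the next step.

Step 20
Reactants: 29 C20 carbinol
Product: 30 cross-conjugated dienone (C20 ketone flanked by C7=C8 of the dihydropyran and C22=C33 of the cyclopentene)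
Conditions: Dess–Martin periodinane, NaHCO3, CH2Cl2, 0 °C → rt
Reagents that add atoms: none
Why: Dess–Martin oxidation of the bis-allylic alcohol under buffered conditions, which spare the enol ether and the exocyclic alkene.

Step 21
Reactants: 30 cross-conjugated dienone
Product: 31 sterhirsutin D methyl ester
Conditions: Sc(OTf)3 (10 mol%), LiClO4, ClCH2CH2Cl, 40 °C
Reagents that add atoms: none
Why: Lewis-acid-catalysed Nazarov cyclisation of a 2-alkoxy dienone (4π conrotatory closure forming C7–C33 and ring D), in which C7 bonds to the convex face of the ring E/ring F bicycle anti to ring F and so sets C33, proton loss from C7 keeps the enol-ether double bond at C7=C8, and protonation at C22 gives the only unstrained (cis) ring D/ring E fusion.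

Step 22
Reactants: 31 sterhirsutin D methyl ester
Product: 32 sterhirsutin D
Conditions: LiOH, THF/MeOH/H2O, 50 °C; then 1 M HCl to pH 3
Reagents that add atoms: lithium hydroxide, [Li+].[OH-]
Why: Saponification (BAc2) of the methyl ester on the convex face, under aqueous base that the cis ring fusions and the α-alkoxy enone tolerate.

Compound list
1 | 3-methylbut-3-en-2-one | CC(=C)C(C)=O | starting material
2 | 3-methyl-2-(triisopropylsilyloxy)buta-1,3-diene | C=C(C)C(=C)O[Si](C(C)C)(C(C)C)C(C)C | intermediate
3 | cyclopent-2-en-1-one | O=C1C=CCC1 | starting material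
4 | (3aS,7aR)-6-methyl-5-(triisopropylsilyloxy)-2,3,3a,4,7,7a-hexahydro-1H-inden-1-one (cis-fused) | CC1=C(O[Si](C(C)C)(C(C)C)C(C)C)C[C@@H]2CCC(=O)[C@@H]2C1 | intermediate
5 | (3aS,6R,7aR)-6-chloro-6-methylhexahydro-1H-indene-1,5(4H)-dione (Cl syn to the ring-fusion hydrogens) | O=C1C[C@@H]2CCC(=O)[C@@H]2C[C@@]1(C)Cl | intermediate
6 | (3a'S,6'R,7a'R)-6'-chloro-6'-methylhexahydrospiro[1,3-dioxolane-2,1'-inden]-5'(4'H)-one | O=C1C[C@@H]2CCC3(OCCO3)[C@@H]2C[C@@]1(C)Cl | intermediate
7 | cyclopropanone bridging C25 and C26 of the diquinane dioxolane (C28 carbonyl on the convex face) | O=C1[C@@H]2[C@@]1(C)C[C@@H]3[C@H]2CCC34OCCO4 | intermediate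
8 | methyl (2'S,3a'R,6a'S)-2'-methylhexahydro-1'H-spiro[1,3-dioxolane-2,4'-pentalene]-2'-carboxylate | COC(=O)[C@@]1(C)C[C@@H]2CCC3(OCCO3)[C@@H]2C1 | intermediate
9 | methyl (2S,3aR,6aS)-2-methyl-4-oxooctahydropentalene-2-carboxylate | COC(=O)[C@@]1(C)C[C@@H]2CCC(=O)[C@@H]2C1 | intermediate
10 | methyl (2S,3aR,6aR)-4-bromo-5-formyl-2-methyl-1,2,3,3a,6,6a-hexahydropentalene-2-carboxylate | COC(=O)[C@@]1(C)C[C@@H]2CC(C=O)=C(Br)[C@@H]2C1 | intermediate
11 | methyl (2S,3aR,6aS)-5-formyl-2,4-dimethyl-1,2,3,3a,6,6a-hexahydropentalene-2-carboxylate | COC(=O)[C@@]1(C)C[C@@H]2CC(C=O)=C(C)[C@@H]2C1 | intermediate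
12 | cyclohex-2-en-1-one | O=C1C=CCCC1 | starting material
13 | 2-methylpropene | CC(C)=C | starting material
14 | (1R,6S)-7,7-dimethylbicyclo[4.2.0]octan-2-one (trans-fused) | O=C1CCC[C@H]2[C@H]1CC2(C)C | intermediate
15 | (1S,6S)-7,7-dimethylbicyclo[4.2.0]octan-2-one (cis-fused) | O=C1CCC[C@H]2[C@@H]1CC2(C)C | intermediate
16 | methyl (1S,6S)-7,7-dimethyl-2-oxobicyclo[4.2.0]octane-3-carboxylate | O=C1C(C(=O)OC)CC[C@H]2[C@@H]1CC2(C)C | intermediate
17 | methyl (1S,3R,6S)-3,7,7-trimethyl-2-oxobicyclo[4.2.0]octane-3-carboxylate | O=C1[C@](C)(C(=O)OC)CC[C@H]2[C@@H]1CC2(C)C | intermediate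
18 | methyl (1S,2S,3R,6S)-3,7,7-trimethyl-5'-oxospiro[bicyclo[4.2.0]octane-2,2'-oxolane]-3-carboxylate | O=C1CC[C@@]2(O1)[C@](C)(C(=O)OC)CC[C@H]3[C@@H]2CC3(C)C | intermediate
19 | bridged β-keto lactone (lactone spanning the carbinol carbon and the α-carbon of the new cyclopentanone) | O=C1O[C@]2(C[C@H]1C3=O)[C@@]3(C)CC[C@H]4[C@@H]2CC4(C)C | intermediate
20 | 1-hydroxy-4,4,8-trimethyltricyclo[6.3.0.0(2,5)]undecan-9-one (1-OH syn, 8-CH3 anti to the cis-fused cyclobutane) | O[C@]1(CCC2=O)[C@@]2(C)CC[C@H]3[C@@H]1CC3(C)C | intermediate
21 | 4,4,8-trimethyltricyclo[6.3.0.0(2,5)]undecane-1,9-diol (9-OH cis to 8-CH3) | O[C@]1(CC[C@H]2O)[C@@]2(C)CC[C@H]3[C@@H]1CC3(C)C | intermediate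
22 | 9-(4-methylbenzenesulfonate) of diol 21 | O[C@]1(CC[C@H]2OS(=O)(=O)c4ccc(C)cc4)[C@@]2(C)CC[C@H]3[C@@H]1CC3(C)C | intermediate
23 | (1S,4E,9S)-4,11,11-trimethylbicyclo[7.2.0]undec-4-en-8-one (cis-fused) | O=C1CC/C=C(\C)CC[C@H]2[C@@H]1CC2(C)C | intermediate
24 | (1S,4E,9R)-4,11,11-trimethylbicyclo[7.2.0]undec-4-en-8-one (trans-fused) | O=C1CC/C=C(\C)CC[C@H]2[C@H]1CC2(C)C | intermediate
25 | (1S,4E,9R)-4,11,11-trimethyl-8-methylidenebicyclo[7.2.0]undec-4-ene (ent-β-caryophyllene) | C=C1CC/C=C(\C)CC[C@H]2[C@H]1CC2(C)C | intermediate
26 | prop-2-enal (acrolein) | C=CC=O | starting material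
27 | caryophyllane-fused 3,4-dihydro-2H-pyran (caryophyllene numbering 1S,4S,5R,9R; O on C4) | C=C1CC[C@@H]2CC=CO[C@@]2(C)CC[C@H]3[C@H]1CC3(C)C | intermediate
28 | C8-lithio derivative of 27 | C=C1CC[C@@H]2CC=C([Li])O[C@@]2(C)CC[C@H]3[C@H]1CC3(C)C | intermediate
29 | C20 carbinol linking C8 of 27 to C22 of the hexahydropentalene ester (C20 epimers) | C=C1CC[C@@H]2CC=C(O[C@@]2(C)CC[C@H]3[C@H]1CC3(C)C)C(O)C4=C(C)[C@@H]5C[C@@](C)(C(=O)OC)C[C@@H]5C4 | intermediate
30 | cross-conjugated dienone (C20 ketone) | C=C1CC[C@@H]2CC=C(O[C@@]2(C)CC[C@H]3[C@H]1CC3(C)C)C(=O)C4=C(C)[C@@H]5C[C@@](C)(C(=O)OC)C[C@@H]5C4 | intermediate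
31 | sterhirsutin D methyl ester | C=C1CC[C@@H]2CC3=C(O[C@@]2(C)CC[C@H]2[C@H]1CC2(C)C)C(=O)[C@@H]1C[C@H]2C[C@](C)(C(=O)OC)C[C@H]2[C@]31C | intermediate
32 | sterhirsutin D | C=C1CC[C@@H]2CC3=C(O[C@@]2(C)CC[C@H]2[C@H]1CC2(C)C)C(=O)[C@@H]1C[C@H]2C[C@](C)(C(=O)O)C[C@H]2[C@]31C | target

Total step count: 22. Longest linear sequence: 14 steps (12 and 13 to 32, through steps 9–18 and 19–22); the other branch runs 12 steps (steps 1–8 and 19–22).

Steps most likely to fail

Step 18. The cycloaddition may be sluggish because acrolein is only a weakly electrophilic oxadiene, so polymerisation or ene reaction can overtake it, and the facial selectivity on the flexible nine-membered ring may be incomplete. The fallback sets out from 25 and comes back at 27, and replaces acrolein by a far more electrophilic oxadiene. Methylene Meldrum's acid, generated in situ from Meldrum's acid and formaldehyde by Knoevenagel condensation, should add to the strained alkene of 25 at room temperature to give the pyranodioxinone cycloadduct F1. Heating F1 in aqueous pyridine hydrolyses the ketene acetal and decarboxylates the resulting malonic half-lactone to the δ-lactone F2. Reduction with i-Bu2AlH at −78 °C gives the lactol F3, and mesylation–elimination (MeSO2Cl, Et3N) returns dihydropyran 27.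

Step 21. Ring closure may stall at the crowded quaternary C33, or the Lewis acid may ionise the tertiary C10–O bond or isomerise the exocyclic alkene before cyclisation. The fallback sets out from 11 and 25 and comes back at 31; it closes ring D before the caryophyllane is present and forms ring C last by cycloaddition. 1-Ethoxyvinyllithium adds to 11 to give the carbinol F4, and Dess–Martin oxidation gives the 2-ethoxy dienone F5. Nazarov cyclisation of F5, now under a strong acid such as BF3·OEt2 and with an unsubstituted C7 terminus, gives the triquinane 2-ethoxy enone F6, and aqueous acid frees the diosphenol F7. Heating F7 with paraformaldehyde and 25 should hydroxymethylate C7 and dehydrate to the α-methylene 1,2-dione, which is trapped by the strained alkene of 25 in an oxa-Diels–Alder reaction to give 31.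

Step 5. Loss of HCl or substitution by methoxide may outrun cyclopropanone formation, or the reaction may leak through an oxyallyl intermediate and lose stereospecificity at C26; an imperfect convex/concave ratio from step 3 would also surface here. The fallback sets out from 3 and comes back at 8, and contracts the ring by a semipinacol shift of an epoxide instead of a halo ketone. Diels–Alder reaction of 3 with isoprene under the catalyst of step 2 gives the hydrindenone F8 (either regioisomer leads to the same ring F), and ketalisation with ethylene glycol and pyridinium tosylate gives F9. m-Chloroperbenzoic acid epoxidises the convex face to F10. BF3·OEt2 at −78 °C opens the epoxide at the tertiary carbon with anti 1,2-shift of the ring CH2, again inverting C26, to give the aldehyde F11. Oxidation with NaClO2 gives the acid F12, and MeI/K2CO3 returns ester 8.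

Further compounds
F1 | step 18 | pyranodioxinone cycloadduct of 25 with methylene Meldrum's acid | C=C1CC[C@@H]2CC3=C(OC(C)(C)OC3=O)O[C@@]2(C)CC[C@H]4[C@H]1CC4(C)C
F2 | step 18 | caryophyllane-fused δ-lactone (tetrahydropyran-2-one, ring O on C4) | C=C1CC[C@@H]2CCC(=O)O[C@@]2(C)CC[C@H]3[C@H]1CC3(C)C
F3 | step 18 | caryophyllane-fused lactol (anomers) | C=C1CC[C@@H]2CCC(O)O[C@@]2(C)CC[C@H]3[C@H]1CC3(C)C
F4 | step 21 | 1-ethoxyvinyl carbinol from 11 (C20 epimers) | CCOC(=C)C(O)C1=C(C)[C@@H]2C[C@@](C)(C(=O)OC)C[C@@H]2C1
F5 | step 21 | 2-ethoxy dienone | CCOC(=C)C(=O)C1=C(C)[C@@H]2C[C@@](C)(C(=O)OC)C[C@@H]2C1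
F6 | step 21 | triquinane 2-ethoxy enone (rings D, E and F; cis-anti-cis) | C3=C(OCC)C(=O)[C@@H]1C[C@H]2C[C@](C)(C(=O)OC)C[C@H]2[C@]31C
F7 | step 21 | triquinane diosphenol (2-hydroxy enone) | C3=C(O)C(=O)[C@@H]1C[C@H]2C[C@](C)(C(=O)OC)C[C@H]2[C@]31C
F8 | step 5 | (3aS,7aR)-5-methyl-2,3,3a,4,7,7a-hexahydro-1H-inden-1-one | C1=C(C)C[C@@H]2CCC(=O)[C@@H]2C1
F9 | step 5 | ethylene ketal of F8 | C1=C(C)C[C@@H]2CCC3(OCCO3)[C@@H]2C1
F10 | step 5 | convex-face epoxide of F9 | C[C@]12C[C@@H]3CCC4(OCCO4)[C@@H]3C[C@H]1O2
F11 | step 5 | ring-contracted aldehyde (formyl analogue of 8) | O=C[C@@]1(C)C[C@@H]2CCC3(OCCO3)[C@@H]2C1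
F12 | step 5 | carboxylic acid corresponding to 8 | OC(=O)[C@@]1(C)C[C@@H]2CCC3(OCCO3)[C@@H]2C1
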